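Everything rests on cutting the O9'–C7 bond of the tetrahydrofuran (ring atoms O9', C7, C8, C8', C9'). Once it is gone both aryl-C3 halves are alike, so the skeleton is the (8R,8'R) dimer of one hydroferulic acid unit and the ring 8,8'-cis relationship comes with it. The key step exploits that C7 is the only benzylic carbon delta to O9' (C7' is gamma): an O9' radical takes a C7 hydrogen, the benzylic centre is oxidised, and the returning hydroxyl closes the ring and sets C7 in the same operation. Its precursor is the acyclic 9-O-stearoyl dibenzylbutanediol that carries a phthalimide on O9' and silyl-protected phenols.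

Key step: step 7

Remark: lignan numbering is used (C7/C7' benzylic, C8/C8' methine, C9/C9' oxymethylene; the unprimed half bears the ring aryl group and the stearate). The given SMILES decodes as 7S,8R,8'R, that is oxolane 2S,3R,4R with 2,3-trans and 3,4-cis substituents, the 9-stearate of (+)-lariciresinol. TIPS = triisopropylsilyl.

Step 1
Reactants: 1 hydroferulic acid
Product: 3 O-TIPS-hydroferulic acid (3-[3-methoxy-4-(triisopropylsilyloxy)phenyl]propanoic acid), via bis-TIPS silyl ester 2 (not isolated)
Conditions: TIPSCl (2.2 equiv), imidazole, DMF, rt; then K2CO3, THF–MeOH–H2O, rt; 1 M HCl to pH 4, 0 °C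
Reagents that add atoms: triisopropylsilyl chloride, CC(C)[Si](Cl)(C(C)C)C(C)C
Why: Imidazole-promoted silylation caps both acidic oxygens, and the silyl ester of 2 is far more labile than the hindered aryl silyl ether, so brief K2CO3 hydrolysis should free only the acid; a fluoride-labile phenol mask is chosen because it tolerates amide base, hydride and light and spares the last step any hydrogenolysis next to the benzylic C7–O bond.

Step 2
Reactants: 3 O-TIPS-hydroferulic acid; 4 (S)-4-isopropyloxazolidin-2-one
Product: 6 N-acyl oxazolidinone monomer ((4S)-4-isopropyl-3-{3-[3-methoxy-4-(triisopropylsilyloxy)phenyl]propanoyl}oxazolidin-2-one), via mixed pivalic anhydride 5 (not isolated)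
Conditions: PivCl, Et3N, THF, −20 °C; then LiCl, 4, −20 °C to rt
Reagents that add atoms: (S)-4-isopropyloxazolidin-2-one (4), CC(C)[C@H]1COC(=O)N1; pivaloyl chloride, CC(C)(C)C(=O)Cl (its acyl group stays only in intermediate 5)
Why: Mixed-anhydride N-acylation of an oxazolidinone in the LiCl/Et3N variant, in which the nitrogen attacks the unhindered carbonyl of 5 rather than the pivaloyl carbonyl and no stereocentre is involved.

Step 3
Reactants: 6 N-acyl oxazolidinone monomer (two molecules)
Product: 8 (2R,3R)-2,3-bis(arylmethyl)succinic bis-imide (aryl = 3-methoxy-4-TIPSO-phenyl; both auxiliaries 4S), via lithium Z-enolate 7 (not isolated)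
Conditions: LiN(iPr)2 (1.1 equiv), THF, −78 °C; then TiCl4 (1.1 equiv), −78 to 0 °C; aq NH4Cl
Reagents that add atoms: LiN(iPr)2, [Li]N(C(C)C)C(C)C (its lithium stays only in intermediate 7)
Why: Oxidative enolate homocoupling, a reaction known for 3-arylpropanoyl oxazolidinones, in which tetravalent titanium takes one electron from each chelated Z-enolate 7 and the C8–C8' bond forms with each carbon reacting on the face remote from the isopropyl group of its (S)-auxiliary; this sets both new centres as R and leaves any minor isomers as separable diastereomers.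

Step 4
Reactants: 8 (2R,3R)-bis-imide
Product: 9 di-O-TIPS (−)-secoisolariciresinol ((2R,3R)-2,3-bis{[3-methoxy-4-(triisopropylsilyloxy)phenyl]methyl}butane-1,4-diol)
Conditions: LiBH4, THF, 0 °C to rt; aq NH4Cl
Reagents that add atoms: none
Why: Reductive cleavage of N-acyl oxazolidinones by LiBH4 takes place at the exocyclic carbonyls, any butyrolactone formed when the first alkoxide attacks the second imide is reduced to the same diol, and C8/C8' are carried through unchanged while the auxiliary is recovered.

Step 5
Reactants: 9 di-O-TIPS (−)-secoisolariciresinol; 10 stearoyl chloride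
Product: 11 mono-stearate ((2R,3R)-4-hydroxy-2,3-bis{[3-methoxy-4-(triisopropylsilyloxy)phenyl]methyl}butyl octadecanoate)
Conditions: 9 (2 equiv), pyridine, CH2Cl2, −20 °C; 10 (1 equiv) by slow addition, to 0 °C; unreacted 9 recovered
Reagents that add atoms: stearoyl chloride (10), CCCCCCCCCCCCCCCCCC(=O)Cl
Why: O-acylation by an acyl chloride, in which the two hydroxyls are homotopic so that either gives 11, excess diol and slow addition tilt the statistics toward the monoester, a later 1,4-acyl shift would be degenerate, and pyridine rather than a trialkylamine avoids ketene formation from 10.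

Step 6
Reactants: 11 mono-stearate; 12 N-hydroxyphthalimide
Product: 13 N-alkoxyphthalimide ((2R,3R)-4-(1,3-dioxoisoindolin-2-yloxy)-2,3-bis{[3-methoxy-4-(triisopropylsilyloxy)phenyl]methyl}butyl octadecanoate)
Conditions: PPh3, DIAD, THF, 0 °C to rt
Reagents that add atoms: N-hydroxyphthalimide (12), O=C1c2ccccc2C(=O)N1O
Why: Mitsunobu reaction with the acidic N–OH of 12 as pronucleophile, an SN2 displacement at primary C9' that exchanges the hydroxyl oxygen for the N–O oxygen destined to become the ring oxygen and leaves C8', the ester and the silyl ethers untouched.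

Step 7
Reactants: 13 N-alkoxyphthalimide
Product: 17 di-O-TIPS (+)-lariciresinol 9-stearate ((2S,3R,4R)-oxolane), via O9' alkoxy radical 14 (not isolated), via C7 benzylic radical 15 (not isolated), via C7 benzylic cation 16 (not isolated)
Conditions: fac-Ir(ppy)3 (1–2 mol %), degassed CH2Cl2–MeCN (2:1), 0.02 M, blue LEDs (450 nm), rt
Reagents that add atoms: none
Why: Proposed new method: excited fac-Ir(ppy)3 passes one electron to the phthalimide of 13, the radical anion breaks at N–O into phthalimide anion and alkoxy radical 14, a 1,5-hydrogen shift through a six-membered transition state moves the spin to C7 (15), the tetravalent iridium complex left by the first event oxidises this electron-rich radical to cation 16, and the O9'–H regenerated by the shift adds to C7 while phthalimide anion removes the proton, so the change is redox-neutral and needs no added oxidant. Nearest precedents by type are the hypoiodite and Pb(OAc)4 ether syntheses, in which an alkoxy radical likewise relays to the delta carbon, the reductive photoredox delta-C–H alkylations that start from N-alkoxyphthalimides, and the acid-induced ring closure of dibenzylbutanediols that carry a 7-hydroxyl. The tetrahydrofuran closes in the 5-exo-trig mode, O9' attacking trigonal C7 whose C7=C1 bond (para-quinoid oxocarbenium form) lies outside the new ring. C7 is controlled by C8, because the planar cation should close through the rotamer holding the aryl group anti to the C9 acyloxymethyl arm (the alternative would put all three ring substituents on one face), which gives 7,8-trans, that is 7S, while C8 and C8' are not touched. The site selectivity needed is secured by distance and bond strength: C7–H is the only weak, hydridic C–H delta to O9', C7'–H is gamma and would need a strained 1,4-shift, and the delta C9–H bonds are strong and deactivated toward an electrophilic oxygen radical by the adjacent ester oxygen. Dilution in solvents without weak C–H bonds disfavours intermolecular abstraction, and the nearly neutral medium keeps O-capture irreversible, so Friedel–Crafts closure onto the C7' arene should not take over.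

Step 8
Reactants: 17 di-O-TIPS (+)-lariciresinol 9-stearate
Product: 18 (+)-lariciresinol 9-O-stearate (target)
Conditions: Bu4NF, AcOH (1:1, 2.5 equiv each), THF, 0 °C
Reagents that add atoms: none
Why: Fluoride-induced cleavage of aryl silyl ethers, buffered with AcOH so that phenoxide-triggered opening at C7, ester cleavage and acid ionisation of the C7–O bond are all avoided and no stereocentre is affected.

Compound list
1 | hydroferulic acid, 3-(4-hydroxy-3-methoxyphenyl)propanoic acid | COc1cc(CCC(=O)O)ccc1O | starting material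
2 | triisopropylsilyl 3-[3-methoxy-4-(triisopropylsilyloxy)phenyl]propanoate | COc1cc(CCC(=O)O[Si](C(C)C)(C(C)C)C(C)C)ccc1O[Si](C(C)C)(C(C)C)C(C)C | intermediate
3 | 3-[3-methoxy-4-(triisopropylsilyloxy)phenyl]propanoic acid | COc1cc(CCC(=O)O)ccc1O[Si](C(C)C)(C(C)C)C(C)C | intermediate
4 | (S)-4-isopropyloxazolidin-2-one | CC(C)[C@H]1COC(=O)N1 | starting material
5 | mixed anhydride of 3 and pivalic acid | COc1cc(CCC(=O)OC(=O)C(C)(C)C)ccc1O[Si](C(C)C)(C(C)C)C(C)C | intermediate
6 | (4S)-4-isopropyl-3-{3-[3-methoxy-4-(triisopropylsilyloxy)phenyl]propanoyl}oxazolidin-2-one | COc1cc(CCC(=O)N2[C@@H](C(C)C)COC2=O)ccc1O[Si](C(C)C)(C(C)C)C(C)C | intermediate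
7 | lithium Z-enolate of 6 | COc1cc(C/C=C(\O[Li])N2[C@@H](C(C)C)COC2=O)ccc1O[Si](C(C)C)(C(C)C)C(C)C | intermediate
8 | (2R,3R)-1,4-bis[(4S)-4-isopropyl-2-oxooxazolidin-3-yl]-2,3-bis{[3-methoxy-4-(triisopropylsilyloxy)phenyl]methyl}butane-1,4-dione | COc1cc(C[C@@H](C(=O)N2[C@@H](C(C)C)COC2=O)[C@H](C(=O)N2[C@@H](C(C)C)COC2=O)Cc2ccc(O[Si](C(C)C)(C(C)C)C(C)C)c(OC)c2)ccc1O[Si](C(C)C)(C(C)C)C(C)C | intermediate
9 | (2R,3R)-2,3-bis{[3-methoxy-4-(triisopropylsilyloxy)phenyl]methyl}butane-1,4-diol | OC[C@H](Cc1ccc(O[Si](C(C)C)(C(C)C)C(C)C)c(OC)c1)[C@@H](Cc1ccc(O[Si](C(C)C)(C(C)C)C(C)C)c(OC)c1)CO | intermediate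
10 | stearoyl chloride | CCCCCCCCCCCCCCCCCC(=O)Cl | starting material
11 | (2R,3R)-4-hydroxy-2,3-bis{[3-methoxy-4-(triisopropylsilyloxy)phenyl]methyl}butyl octadecanoate | CCCCCCCCCCCCCCCCCC(=O)OC[C@H](Cc1ccc(O[Si](C(C)C)(C(C)C)C(C)C)c(OC)c1)[C@@H](Cc1ccc(O[Si](C(C)C)(C(C)C)C(C)C)c(OC)c1)CO | intermediate
12 | N-hydroxyphthalimide | O=C1c2ccccc2C(=O)N1O | starting material
13 | (2R,3R)-4-(1,3-dioxoisoindolin-2-yloxy)-2,3-bis{[3-methoxy-4-(triisopropylsilyloxy)phenyl]methyl}butyl octadecanoate | CCCCCCCCCCCCCCCCCC(=O)OC[C@H](Cc1ccc(O[Si](C(C)C)(C(C)C)C(C)C)c(OC)c1)[C@@H](Cc1ccc(O[Si](C(C)C)(C(C)C)C(C)C)c(OC)c1)CON1C(=O)c2ccccc2C1=O | intermediate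
14 | O9' alkoxy radical derived from 13 | CCCCCCCCCCCCCCCCCC(=O)OC[C@H](Cc1ccc(O[Si](C(C)C)(C(C)C)C(C)C)c(OC)c1)[C@@H](Cc1ccc(O[Si](C(C)C)(C(C)C)C(C)C)c(OC)c1)C[O] | intermediate
15 | C7 benzylic radical bearing the free 9'-hydroxyl | CCCCCCCCCCCCCCCCCC(=O)OC[C@H]([CH]c1ccc(O[Si](C(C)C)(C(C)C)C(C)C)c(OC)c1)[C@@H](Cc1ccc(O[Si](C(C)C)(C(C)C)C(C)C)c(OC)c1)CO | intermediate
16 | C7 benzylic cation bearing the free 9'-hydroxyl | CCCCCCCCCCCCCCCCCC(=O)OC[C@H]([CH+]c1ccc(O[Si](C(C)C)(C(C)C)C(C)C)c(OC)c1)[C@@H](Cc1ccc(O[Si](C(C)C)(C(C)C)C(C)C)c(OC)c1)CO | intermediate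
17 | [(2S,3R,4R)-2-[3-methoxy-4-(triisopropylsilyloxy)phenyl]-4-{[3-methoxy-4-(triisopropylsilyloxy)phenyl]methyl}oxolan-3-yl]methyl octadecanoate | CCCCCCCCCCCCCCCCCC(=O)OC[C@H]1[C@@H](Cc2ccc(O[Si](C(C)C)(C(C)C)C(C)C)c(OC)c2)CO[C@@H]1c1ccc(O[Si](C(C)C)(C(C)C)C(C)C)c(OC)c1 | intermediate
18 | [(2S,3R,4R)-2-(4-hydroxy-3-methoxyphenyl)-4-[(4-hydroxy-3-methoxyphenyl)methyl]oxolan-3-yl]methyl octadecanoate, (+)-lariciresinol 9-O-stearate | CCCCCCCCCCCCCCCCCC(=O)OC[C@H]1[C@@H](Cc2ccc(O)c(OC)c2)CO[C@@H]1c1ccc(O)c(OC)c1 | target

Total step count: 8. Longest linear sequence: 8 steps (1 to 18).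

Steps most likely to fail

Step 7. Several processes could erode the closure:
- back electron transfer, or elimination across the C9'–O–N unit, before the hydrogen shift;
- addition of the oxygen radical to the nearby C7' arene;
- loss of formaldehyde by beta-scission;
- carbon rather than oxygen capture of the cation.

The fallback sets out from 9 and comes back at 18. It moves the ring closure ahead of the esterification and replaces the radical relay by quinone methide chemistry, which is known for 4-alkylguaiacols. Bu4NF/AcOH in THF frees (−)-secoisolariciresinol F1. One equivalent of DDQ (dioxane, solid NaHCO3, rt) dehydrogenates one guaiacyl unit to the para-quinone methide F2. Because C7 and C7' are homotopic in F1, no site selection is needed. The delta hydroxyl adds in a 1,6-sense to give (+)-lariciresinol F3, which should again be 7,8-trans for steric reasons. The oxidation is stopped at partial conversion to limit a second closure, and F1 is recycled. The only aliphatic hydroxyl of F3 is then esterified with stearic acid under Mitsunobu conditions (PPh3, DIAD, THF), which are known to spare phenols, giving 18.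

Step 3. Facial control in the C–C bond formation may be incomplete. Conversion may also be lost through self-acylation of the enolate or attack of the Lewis acid on the silyl ethers. The fallback sets out from 6 and comes back at 9. It builds the two centres one after the other by enolate alkylations of known type.
- Imide 6 is alkylated (NaN(SiMe3)2, THF, −78 °C, tert-butyl bromoacetate) under the same auxiliary bias to the (R)-succinate half-imide F4.
- LiBH4 removes the auxiliary to give hydroxy ester F5, which lactonises under catalytic p-TsOH in warm toluene to the (R)-beta-arylmethyl butyrolactone F6.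
- The electrophile comes from vanillin: TIPSCl/imidazole gives aldehyde F7, NaBH4 gives benzylic alcohol F8, and Appel bromination (PPh3, CBr4) gives benzylic bromide F9.
- The enolate of F6 (LiN(SiMe3)2, THF, −78 °C) is alkylated by F9 anti to the beta substituent to give the trans-(3R,4R)-dibenzylbutyrolactone F10.
- LiBH4 in THF reduces F10 to 9.

Step 5. Over-acylation and poor discrimination between the first and second esterification would waste the diol. The fallback sets out from 9 and comes back at 11. It ties both oxygens to one tin atom so that only one acyl transfer can occur. Bu2SnO in toluene with azeotropic removal of water gives the cyclic dibutylstannylene acetal F11. One equivalent of 10 at 0 °C opens the ring, acylates one oxygen and leaves the other as a poorly nucleophilic chlorostannyl alkoxide. Aqueous work-up hydrolyses that alkoxide to 11.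

Further compounds
F1 | step 7 | (−)-secoisolariciresinol, (2R,3R)-2,3-bis[(4-hydroxy-3-methoxyphenyl)methyl]butane-1,4-diol | OC[C@H](Cc1ccc(O)c(OC)c1)[C@@H](Cc1ccc(O)c(OC)c1)CO
F2 | step 7 | C7 para-quinone methide of F1 (C7=C1 geometry open) | OC[C@H](C=C1C=CC(=O)C(OC)=C1)[C@@H](Cc1ccc(O)c(OC)c1)CO
F3 | step 7 | (+)-lariciresinol, (2S,3R,4R)-oxolane | OC[C@H]1[C@@H](Cc2ccc(O)c(OC)c2)CO[C@@H]1c1ccc(O)c(OC)c1
F4 | step 3 | tert-butyl (3R)-4-[(4S)-4-isopropyl-2-oxooxazolidin-3-yl]-3-{[3-methoxy-4-(triisopropylsilyloxy)phenyl]methyl}-4-oxobutanoate | COc1cc(C[C@@H](C(=O)N2[C@@H](C(C)C)COC2=O)CC(=O)OC(C)(C)C)ccc1O[Si](C(C)C)(C(C)C)C(C)C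
F5 | step 3 | tert-butyl (3R)-4-hydroxy-3-{[3-methoxy-4-(triisopropylsilyloxy)phenyl]methyl}butanoate | COc1cc(C[C@@H](CO)CC(=O)OC(C)(C)C)ccc1O[Si](C(C)C)(C(C)C)C(C)C
F6 | step 3 | (4R)-4-{[3-methoxy-4-(triisopropylsilyloxy)phenyl]methyl}oxolan-2-one | COc1cc(C[C@H]2COC(=O)C2)ccc1O[Si](C(C)C)(C(C)C)C(C)C
F7 | step 3 | 3-methoxy-4-(triisopropylsilyloxy)benzaldehyde | COc1cc(C=O)ccc1O[Si](C(C)C)(C(C)C)C(C)C
F8 | step 3 | [3-methoxy-4-(triisopropylsilyloxy)phenyl]methanol | COc1cc(CO)ccc1O[Si](C(C)C)(C(C)C)C(C)C
F9 | step 3 | [4-(bromomethyl)-2-methoxyphenoxy]triisopropylsilane | COc1cc(CBr)ccc1O[Si](C(C)C)(C(C)C)C(C)C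
F10 | step 3 | (3R,4R)-3,4-bis{[3-methoxy-4-(triisopropylsilyloxy)phenyl]methyl}oxolan-2-one, di-O-TIPS (−)-matairesinol | O=C1OC[C@H](Cc2ccc(O[Si](C(C)C)(C(C)C)C(C)C)c(OC)c2)[C@H]1Cc1ccc(O[Si](C(C)C)(C(C)C)C(C)C)c(OC)c1
F11 | step 5 | (5R,6R)-2,2-dibutyl-5,6-bis{[3-methoxy-4-(triisopropylsilyloxy)phenyl]methyl}-1,3,2-dioxastannepane | CCCC[Sn]1(CCCC)OC[C@H](Cc2ccc(O[Si](C(C)C)(C(C)C)C(C)C)c(OC)c2)[C@@H](Cc2ccc(O[Si](C(C)C)(C(C)C)C(C)C)c(OC)c2)CO1
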